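C40 chain: two Wittig olefinations (C11=C12, then C11'=C12') join the ring-A C15 phosphonium salt 16, the C10 dialdehyde 23 and the ring-B C15 phosphonium salt 22.
Both C15 units come from one cyclohexanone, 10: ring A by enol triflate formation and Sonogashira coupling (C6–C7), ring B by dehydrogenation, acetylide addition and a carbonate-tethered allylic transposition that puts O4' cis to O3'.
The carbocycle is made only once, by closing C2–C3 of ring A (the same bond serves as C2'–C3' of ring B): an enantioselective cobalt/chromium reductive cyclisation of the achiral iodo keto aldehyde 5, i.e. a union of two electrophilic carbons (aldehyde C3, iodide-bearing C2) by polarity reversal at C2.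
Enabling feature: in the 3-hydroxy ring A, C3 is a secondary carbinol between the methylenes C2 and C4, and C2 hangs on the quaternary gem-dimethyl carbon C1 next to C6; so C3 can be an aldehyde carbon and C2 a neopentyl-type radical/alkylchromium that has no β-hydrogen, while the C1 gem-dimethyl group and a C6 carbonyl fold the chain for six-ring closure.
Ring order: the six-membered carbocycle (step 4, used for rings A and B), then a temporary cyclic carbonate on ring B (step 12, removed in step 16).

Key step: step 4

Remark: compounds 1, 13 and 23 are taken as purchasable; ring atoms carry carotenoid locants (ring A = 3-hydroxy end group, ring B = 3',4'-dihydroxy end group, primed).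
Remark: species that a reagent generates stoichiometrically from a numbered compound before the bond-forming event (enolates, acetylide, ylides, bromides, silyl ether) are numbered as non-isolated intermediates; species inside catalytic cycles are described only in the Why line.

Step 1
Reactants: 1 4-hydroxy-3,3-dimethylbutan-2-one
Product: 2 4-iodo-3,3-dimethylbutan-2-one
Conditions: PPh3, I2, imidazole, toluene, 80 °C
Reagents that add atoms: iodine, II
Why: Appel-type iodination, in which the alkoxyphosphonium ion of the neopentyl-type primary alcohol is displaced by iodide on heating and elimination is impossible because the adjacent carbon is quaternary.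

Step 2
Reactants: 2 4-iodo-3,3-dimethylbutan-2-one
Product: 4 1-iodo-2,2-dimethylhept-6-en-3-one, via lithium enolate 3 (not isolated)
Conditions: LiN(i-Pr)2 (LDA), THF, −78 °C; allyl bromide, −78 → 0 °C
Reagents that add atoms: allyl bromide, C=CCBr
Why: Kinetic enolate alkylation, since the methyl group is the only enolisable position of 2 and enolate 3 should be C-allylated far faster than it can displace its own neopentyl iodide.

Step 3
Reactants: 4 1-iodo-2,2-dimethylhept-6-en-3-one
Product: 5 6-iodo-5,5-dimethyl-4-oxohexanal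
Conditions: OsO4 (2 mol %), NaIO4 (2.5 equiv), 2,6-lutidine, 1,4-dioxane/H2O, 25 °C
Reagents that add atoms: sodium periodate (terminal source of the aldehyde oxygen), [Na+].[O-]I(=O)(=O)=O
Why: Lemieux–Johnson oxidative cleavage of the terminal alkene under buffered conditions that should spare the alkyl iodide and keep the 1,4-keto aldehyde from cyclodehydrating to a furan.

Step 4
Reactants: 5 6-iodo-5,5-dimethyl-4-oxohexanal
Product: 7 (4R)-4-hydroxy-2,2-dimethylcyclohexan-1-one, via silyl ether 6 (not isolated)
Conditions: CrCl2 (30 mol %), chiral 1,8-bis(4-isopropyl-4,5-dihydrooxazol-2-yl)-3,6-diphenylcarbazole ligand (33 mol %, enantiomer fixed by a preliminary screen), i-Pr2NEt (60 mol %), cobalt phthalocyanine CoC32H16N8 (5 mol %), Mn powder (3 equiv), Me3SiCl (2 equiv), THF, 25 °C, slow addition of 5; then 1 M HCl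
Reagents that add atoms: none
Why: Proposed new method: a catalytic, enantioselective, intramolecular alkyl Nozaki–Hiyama–Kishi (Barbier-type) reaction in which manganese-generated monovalent cobalt activates the neopentyl-type C–I bond of 5, the primary C2 radical (no β-hydrogen, because C1 is quaternary) is trapped by ligand-bound divalent chromium, the alkylchromium adds to the tethered aldehyde carbon C3, and Me3SiCl silylates the chromium alkoxide to 6 so that trivalent chromium is released for reduction by Mn. The closest known reaction types are the cobalt-catalysed CrCl2 alkylation of aldehydes with primary alkyl iodides, which leaves ketones untouched, and the catalytic asymmetric Nozaki–Hiyama–Kishi allylation and alkenylation with oxazoline-ligated chromium; new is their combination on an unactivated alkyl iodide in a ring closure under ligand control. The ring closes in the 6-exo-trig mode through a chair in which the C1 gem-dimethyl group (Thorpe–Ingold effect) and the sp2 carbon C6 pre-organise the chain. The only new stereocentre, C3, is set by the chiral ligand on chromium, because 5 is achiral. The step needs chemoselectivity for the aldehyde over the ketone, which the substrate secures because the C6 carbonyl is flanked by the quaternary C1 and alkylchromium reagents add only to aldehydes, and it needs trapping of the C2 radical before its 1,2-acyl (Dowd–Beckwith-type) shift, which a high standing concentration of divalent chromium and slow addition of 5 should secure.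

Step 5
Reactants: 7 (4R)-4-hydroxy-2,2-dimethylcyclohexan-1-one
Product: 8 tert-butyl (1R)-3,3-dimethyl-4-oxocyclohexyl carbonate
Conditions: Boc2O (1.3 equiv), DMAP (10 mol %), MeCN, 25 °C
Reagents that add atoms: di-tert-butyl dicarbonate, CC(C)(C)OC(=O)OC(=O)OC(C)(C)C
Why: DMAP-catalysed O-acylation gives a tert-butyl carbonate that is stable to the amide bases of steps 6 and 7, has no enolisable hydrogen and is the internal nucleophile needed in step 12.

Step 6
Reactants: 8 tert-butyl (1R)-3,3-dimethyl-4-oxocyclohexyl carbonate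
Product: 10 tert-butyl (1R)-3,3,5-trimethyl-4-oxocyclohexyl carbonate (both C5 epimers), via lithium enolate 9 (not isolated)
Conditions: LiN(i-Pr)2 (LDA), THF, −78 °C; MeI, −78 → 0 °C
Reagents that add atoms: iodomethane, CI
Why: Enolate methylation at the only enolisable α-carbon (C5, since C1 is quaternary); the new C5 centre forms as an epimer mixture, which is immaterial because C5 becomes sp2 in steps 7 and 10.

Step 7
Reactants: 10 tert-butyl (1R)-3,3,5-trimethyl-4-oxocyclohexyl carbonate
Product: 12 (4R)-4-[(tert-butoxycarbonyl)oxy]-2,6,6-trimethylcyclohex-1-en-1-yl trifluoromethanesulfonate, via lithium enolate 11 (not isolated)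
Conditions: LiN(i-Pr)2 (LDA), THF, −78 °C; PhNTf2, −78 → 25 °C
Reagents that add atoms: N-phenylbis(trifluoromethanesulfonimide), O=S(=O)(N(c1ccccc1)S(=O)(=O)C(F)(F)F)C(F)(F)F
Why: Enol triflate formation, in which deprotonation is possible only at C5 so that both epimers of 10 converge on the tetrasubstituted C5=C6 enolate, which is O-sulfonylated without touching C3.

Step 8
Reactants: 12 (4R)-4-[(tert-butoxycarbonyl)oxy]-2,6,6-trimethylcyclohex-1-en-1-yl trifluoromethanesulfonate; 13 (2E)-3-methylpent-2-en-4-yn-1-ol
Product: 14 tert-butyl (1R)-4-[(3E)-5-hydroxy-3-methylpent-3-en-1-yn-1-yl]-3,5,5-trimethylcyclohex-3-en-1-yl carbonate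
Conditions: Pd(PPh3)4 (5 mol %), CuI (10 mol %), i-Pr2NH, THF, 25 → 45 °C
Reagents that add atoms: none
Why: Sonogashira coupling of the alkenyl triflate with the terminal alkyne under zerovalent palladium forms C6–C7, and the 9E double bond arrives with 13 and is not involved.

Step 9
Reactants: 14 tert-butyl (1R)-4-[(3E)-5-hydroxy-3-methylpent-3-en-1-yn-1-yl]-3,5,5-trimethylcyclohex-3-en-1-yl carbonate
Product: 16 {(2E)-5-[(4R)-4-[(tert-butoxycarbonyl)oxy]-2,6,6-trimethylcyclohex-1-en-1-yl]-3-methylpent-2-en-4-yn-1-yl}triphenylphosphonium bromide, via allylic bromide 15 (not isolated)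
Conditions: CBr4 (1.2 equiv), PPh3 (1.2 equiv), CH2Cl2, 0 °C; then PPh3 (1.2 equiv), 25 °C
Reagents that add atoms: tetrabromomethane, BrC(Br)(Br)Br; triphenylphosphine, c1ccc(cc1)P(c1ccccc1)c1ccccc1
Why: Appel bromination of the primary allylic alcohol by SN2 (9E retained) followed by quaternisation of PPh3 gives the Wittig salt without acid, so the carbonate should survive.

Step 10
Reactants: 10 tert-butyl (1R)-3,3,5-trimethyl-4-oxocyclohexyl carbonate
Product: 17 tert-butyl (1S)-3,5,5-trimethyl-4-oxocyclohex-2-en-1-yl carbonate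
Conditions: IBX (2.5 equiv), DMSO/fluorobenzene, 70 °C
Reagents that add atoms: none
Why: IBX dehydrogenation of a ketone to the enone, where enolisation is possible only toward C5', loss of the ring hydrogen at C4' should give the conjugated endocyclic alkene and the quaternary C1' excludes a second dehydrogenation (C3' is untouched and changes its descriptor only by priority).

Step 11
Reactants: 17 tert-butyl (1S)-3,5,5-trimethyl-4-oxocyclohex-2-en-1-yl carbonate; 13 (2E)-3-methylpent-2-en-4-yn-1-ol
Product: 19 tert-butyl (1S)-4-hydroxy-4-[(3E)-5-hydroxy-3-methylpent-3-en-1-yn-1-yl]-3,5,5-trimethylcyclohex-2-en-1-yl carbonate (both C4 epimers), via dilithio alkynoxide 18 (not isolated)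
Conditions: 13 (1.5 equiv), n-BuLi (3.0 equiv), THF, −78 → 0 °C; then 17, −78 °C; H2O
Reagents that add atoms: none
Why: 1,2-Addition of a lithium acetylide to the enone carbonyl, run cold so that the carbonate is not attacked; the new C6' carbinol centre forms as a mixture and is erased in step 12.

Step 12
Reactants: 19 tert-butyl (1S)-4-hydroxy-4-[(3E)-5-hydroxy-3-methylpent-3-en-1-yn-1-yl]-3,5,5-trimethylcyclohex-2-en-1-yl carbonate
Product: 20 (3aS,7aR)-6-[(3E)-5-hydroxy-3-methylpent-3-en-1-yn-1-yl]-5,5,7-trimethyl-3a,4,5,7a-tetrahydro-1,3-benzodioxol-2-one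
Conditions: (1S)-camphor-10-sulfonic acid (10 mol %), CH2Cl2, −20 → 0 °C
Reagents that add atoms: none
Why: Proposed new method: acid ionises the tertiary, allylic and propargylic C6'–OH to a delocalised cation that is captured at C4' by the carbonyl oxygen of the neighbouring C3' tert-butyl carbonate (five-membered ring, necessarily cis-fused) with loss of isobutene and formation of the conjugated C5'=C6' enyne, so that C4' is set by the tether from C3' and both C6' epimers converge; the closest known reaction types are the acid-catalysed anionotropic 1,3-transposition of tertiary alkynyl vinyl carbinols and the capture of iodonium or epoxonium centres by tert-butyl carbonates to give cyclic carbonates.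

Step 13
Reactants: 20 (3aS,7aR)-6-[(3E)-5-hydroxy-3-methylpent-3-en-1-yn-1-yl]-5,5,7-trimethyl-3a,4,5,7a-tetrahydro-1,3-benzodioxol-2-one
Product: 22 {(2E)-3-methyl-5-[(3aS,7aR)-5,5,7-trimethyl-2-oxo-3a,4,5,7a-tetrahydro-1,3-benzodioxol-6-yl]pent-2-en-4-yn-1-yl}triphenylphosphonium bromide, via allylic bromide 21 (not isolated)
Conditions: CBr4 (1.2 equiv), PPh3 (1.2 equiv), CH2Cl2, 0 °C; then PPh3 (1.2 equiv), 25 °C
Reagents that add atoms: tetrabromomethane, BrC(Br)(Br)Br; triphenylphosphine, c1ccc(cc1)P(c1ccccc1)c1ccccc1
Why: Appel bromination and quaternisation as in step 9, under neutral conditions to which the cyclic carbonate and the 9'E double bond should be inert.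

Step 14
Reactants: 16 {(2E)-5-[(4R)-4-[(tert-butoxycarbonyl)oxy]-2,6,6-trimethylcyclohex-1-en-1-yl]-3-methylpent-2-en-4-yn-1-yl}triphenylphosphonium bromide; 23 (2E,4E,6E)-2,7-dimethylocta-2,4,6-trienedial
Product: 25 tert-butyl (1R)-3,5,5-trimethyl-4-[(3E,5E,7E,9E,11E)-3,7,12-trimethyl-13-oxotrideca-3,5,7,9,11-pentaen-1-yn-1-yl]cyclohex-3-en-1-yl carbonate, via ylide 24 (not isolated)
Conditions: 23 (3 equiv), 1,2-epoxybutane/toluene, 65 °C
Reagents that add atoms: none
Why: Wittig olefination under neutral conditions (bromide opens the epoxide and the alkoxide formed deprotonates the salt), in which excess dialdehyde favours mono-olefination and the hindered 11Z isomer of the new C11=C12 bond should equilibrate thermally to E at the reaction temperature.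

Step 15
Reactants: 25 tert-butyl (1R)-3,5,5-trimethyl-4-[(3E,5E,7E,9E,11E)-3,7,12-trimethyl-13-oxotrideca-3,5,7,9,11-pentaen-1-yn-1-yl]cyclohex-3-en-1-yl carbonate; 22 {(2E)-3-methyl-5-[(3aS,7aR)-5,5,7-trimethyl-2-oxo-3a,4,5,7a-tetrahydro-1,3-benzodioxol-6-yl]pent-2-en-4-yn-1-yl}triphenylphosphonium bromide
Product: 27 (3R,3'S,4'R)-3-[(tert-butoxycarbonyl)oxy]-7,8,7',8'-tetradehydro-β,β-carotene-3',4'-diyl carbonate (all-E), via ylide 26 (not isolated)
Conditions: 1,2-epoxybutane/toluene, 65 °C, argon, dark
Reagents that add atoms: none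
Why: The second Wittig olefination forms C11'=C12' and completes the C40 chain under neutral conditions that keep both carbonates, and thermal equilibration should again favour E at the new bond.

Step 16
Reactants: 27 (3R,3'S,4'R)-3-[(tert-butoxycarbonyl)oxy]-7,8,7',8'-tetradehydro-β,β-carotene-3',4'-diyl carbonate (all-E)
Product: 28 (3R,3'S,4'R)-7,8,7',8'-tetradehydro-β,β-carotene-3,3',4'-triol (all-E)
Conditions: NaOMe (30 mol %), MeOH/THF, 25 → 40 °C, argon, dark
Reagents that add atoms: none
Why: Base-catalysed transesterification (methanolysis) of the cyclic and the tert-butyl carbonate frees the three hydroxyls without acid, which the allylic C4' alcohol and the polyene would not tolerate, and touches no stereocentre or double bond.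

Compound list
1 | 4-hydroxy-3,3-dimethylbutan-2-one | CC(=O)C(C)(C)CO | starting material
2 | 4-iodo-3,3-dimethylbutan-2-one | CC(=O)C(C)(C)CI | intermediate
3 | lithium 4-iodo-3,3-dimethylbut-1-en-2-olate | C=C(O[Li])C(C)(C)CI | intermediate (not isolated)
4 | 1-iodo-2,2-dimethylhept-6-en-3-one | C=CCCC(=O)C(C)(C)CI | intermediate
5 | 6-iodo-5,5-dimethyl-4-oxohexanal | O=CCCC(=O)C(C)(C)CI | intermediate
6 | (4R)-2,2-dimethyl-4-[(trimethylsilyl)oxy]cyclohexan-1-one | O=C1C(C)(C)C[C@H](O[Si](C)(C)C)CC1 | intermediate (not isolated)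
7 | (4R)-4-hydroxy-2,2-dimethylcyclohexan-1-one | O=C1C(C)(C)C[C@H](O)CC1 | intermediate
8 | tert-butyl (1R)-3,3-dimethyl-4-oxocyclohexyl carbonate | O=C1C(C)(C)C[C@H](OC(=O)OC(C)(C)C)CC1 | intermediate
9 | lithium (4R)-4-[(tert-butoxycarbonyl)oxy]-6,6-dimethylcyclohex-1-en-1-olate | CC1(C)C[C@H](OC(=O)OC(C)(C)C)CC=C1O[Li] | intermediate (not isolated)
10 | tert-butyl (1R)-3,3,5-trimethyl-4-oxocyclohexyl carbonate (both C5 epimers) | O=C1C(C)(C)C[C@H](OC(=O)OC(C)(C)C)CC1C | intermediate
11 | lithium (4R)-4-[(tert-butoxycarbonyl)oxy]-2,6,6-trimethylcyclohex-1-en-1-olate | CC1=C(O[Li])C(C)(C)C[C@H](OC(=O)OC(C)(C)C)C1 | intermediate (not isolated)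
12 | (4R)-4-[(tert-butoxycarbonyl)oxy]-2,6,6-trimethylcyclohex-1-en-1-yl trifluoromethanesulfonate | CC1=C(OS(=O)(=O)C(F)(F)F)C(C)(C)C[C@H](OC(=O)OC(C)(C)C)C1 | intermediate
13 | (2E)-3-methylpent-2-en-4-yn-1-ol | C#C/C(C)=C/CO | starting material
14 | tert-butyl (1R)-4-[(3E)-5-hydroxy-3-methylpent-3-en-1-yn-1-yl]-3,5,5-trimethylcyclohex-3-en-1-yl carbonate | CC1=C(C#C/C(C)=C/CO)C(C)(C)C[C@H](OC(=O)OC(C)(C)C)C1 | intermediate
15 | tert-butyl (1R)-4-[(3E)-5-bromo-3-methylpent-3-en-1-yn-1-yl]-3,5,5-trimethylcyclohex-3-en-1-yl carbonate | CC1=C(C#C/C(C)=C/CBr)C(C)(C)C[C@H](OC(=O)OC(C)(C)C)C1 | intermediate (not isolated)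
16 | {(2E)-5-[(4R)-4-[(tert-butoxycarbonyl)oxy]-2,6,6-trimethylcyclohex-1-en-1-yl]-3-methylpent-2-en-4-yn-1-yl}triphenylphosphonium bromide | CC1=C(C#C/C(C)=C/C[P+](c2ccccc2)(c2ccccc2)c2ccccc2)C(C)(C)C[C@H](OC(=O)OC(C)(C)C)C1.[Br-] | intermediate
17 | tert-butyl (1S)-3,5,5-trimethyl-4-oxocyclohex-2-en-1-yl carbonate | CC1=C[C@@H](OC(=O)OC(C)(C)C)CC(C)(C)C1=O | intermediate
18 | lithium (2E)-5-lithio-3-methylpent-2-en-4-yn-1-olate | [Li]C#C/C(C)=C/CO[Li] | intermediate (not isolated)
19 | tert-butyl (1S)-4-hydroxy-4-[(3E)-5-hydroxy-3-methylpent-3-en-1-yn-1-yl]-3,5,5-trimethylcyclohex-2-en-1-yl carbonate (both C4 epimers) | CC1=C[C@@H](OC(=O)OC(C)(C)C)CC(C)(C)C1(O)C#C/C(C)=C/CO | intermediate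
20 | (3aS,7aR)-6-[(3E)-5-hydroxy-3-methylpent-3-en-1-yn-1-yl]-5,5,7-trimethyl-3a,4,5,7a-tetrahydro-1,3-benzodioxol-2-one | OC/C=C(\C)C#CC1=C(C)[C@@H](O2)[C@@H](OC2=O)CC1(C)C | intermediate
21 | (3aS,7aR)-6-[(3E)-5-bromo-3-methylpent-3-en-1-yn-1-yl]-5,5,7-trimethyl-3a,4,5,7a-tetrahydro-1,3-benzodioxol-2-one | BrC/C=C(\C)C#CC1=C(C)[C@@H](O2)[C@@H](OC2=O)CC1(C)C | intermediate (not isolated)
22 | {(2E)-3-methyl-5-[(3aS,7aR)-5,5,7-trimethyl-2-oxo-3a,4,5,7a-tetrahydro-1,3-benzodioxol-6-yl]pent-2-en-4-yn-1-yl}triphenylphosphonium bromide | [Br-].c1ccccc1[P+](c1ccccc1)(c1ccccc1)C/C=C(\C)C#CC1=C(C)[C@@H](O2)[C@@H](OC2=O)CC1(C)C | intermediate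
23 | (2E,4E,6E)-2,7-dimethylocta-2,4,6-trienedial | O=C/C(C)=C/C=C/C=C(C)/C=O | starting material
24 | triphenylphosphonium ylide of 16 | CC1=C(C#C/C(C)=C/C=P(c2ccccc2)(c2ccccc2)c2ccccc2)C(C)(C)C[C@H](OC(=O)OC(C)(C)C)C1 | intermediate (not isolated)
25 | tert-butyl (1R)-3,5,5-trimethyl-4-[(3E,5E,7E,9E,11E)-3,7,12-trimethyl-13-oxotrideca-3,5,7,9,11-pentaen-1-yn-1-yl]cyclohex-3-en-1-yl carbonate | CC1=C(C#C/C(C)=C/C=C/C(C)=C/C=C/C=C(C)/C=O)C(C)(C)C[C@H](OC(=O)OC(C)(C)C)C1 | intermediate
26 | triphenylphosphonium ylide of 22 | c1ccccc1P(c1ccccc1)(c1ccccc1)=C/C=C(\C)C#CC1=C(C)[C@@H](O2)[C@@H](OC2=O)CC1(C)C | intermediate (not isolated)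
27 | (3R,3'S,4'R)-3-[(tert-butoxycarbonyl)oxy]-7,8,7',8'-tetradehydro-β,β-carotene-3',4'-diyl carbonate (all-E) | CC1=C(C#C/C(C)=C/C=C/C(C)=C/C=C/C=C(C)/C=C/C=C(\C)C#CC2=C(C)[C@@H](O3)[C@@H](OC3=O)CC2(C)C)C(C)(C)C[C@H](OC(=O)OC(C)(C)C)C1 | intermediate
28 | (3R,3'S,4'R)-7,8,7',8'-tetradehydro-β,β-carotene-3,3',4'-triol (all-E) | CC1=C(C#C/C(C)=C/C=C/C(C)=C/C=C/C=C(C)/C=C/C=C(\C)C#CC2=C(C)[C@@H](O)[C@@H](O)CC2(C)C)C(C)(C)C[C@H](O)C1 | target

Total step count: 16.
Longest linear sequence: 12 steps (1–6, 7–9, 14, 15, 16; the ring-B branch 1–6, 10–13, 15, 16 is equally long).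

Steps most likely to fail

1. Step 4 (proposed new method). The chromium ligand sphere may give poor enantiofacial control with an unactivated alkylchromium, or the C2 radical may leak into the 1,2-acyl shift before it is trapped. The fallback sets out from 5 and returns at 7. The C2–C3 bond would be closed without asymmetric induction by the established stoichiometric alkylchromium protocol (excess CrCl2, catalytic cobalt phthalocyanine CoC32H16N8, DMF, 25 °C, high chromium concentration) to give racemic 4-hydroxy-2,2-dimethylcyclohexan-1-one F1. Dess–Martin oxidation would level the carbinol to the achiral 2,2-dimethylcyclohexane-1,4-dione F2. An NADPH-dependent ketoreductase with glucose/glucose dehydrogenase recycling, which should not accept the carbonyl shielded by the gem-dimethyl group, would then reduce the other carbonyl enantioselectively to 7, as enzymes of this class do for the 2,2,6-trimethyl homologue.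

2. Step 12 (proposed new method). The tert-butyl carbonate may be lost before it can capture the cation, or the delocalised cation may be captured by water or may lose a proton, so that the cis relationship of O3' and O4' is eroded. The fallback sets out from 19 and returns at 20. The transposition would be run as a plain anionotropic rearrangement in dilute aqueous H2SO4/acetone, where external water captures C4' from both faces, to give tert-butyl (1S)-2-hydroxy-4-[(3E)-5-hydroxy-3-methylpent-3-en-1-yn-1-yl]-3,5,5-trimethylcyclohex-3-en-1-yl carbonate F3 as a pair of epimers at the new carbinol carbon. Catalytic DBU in CH2Cl2 would then close the five-membered carbonate from the cis epimer only (alkoxide attack on the neighbouring carbonate with loss of tert-butanol) to give 20, which is separated. The trans epimer would be returned to the acid for re-equilibration through the same cation.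

3. Step 15. Double-bond geometry may be lost: Z olefin at the new C11'=C12' bond and E-to-Z leakage at C9'=C10' through the delocalised allylic ylide at 65 °C. The fallback sets out from 21 and returns at 27. Bromide 21, prepared as in step 13 but not quaternised, would be heated with P(OEt)3 (Michaelis–Arbuzov reaction) to give diethyl {(2E)-3-methyl-5-[(3aS,7aR)-5,5,7-trimethyl-2-oxo-3a,4,5,7a-tetrahydro-1,3-benzodioxol-6-yl]pent-2-en-4-yn-1-yl}phosphonate F4. Its sodium salt (NaN(SiMe3)2, THF, −78 °C) would be condensed with aldehyde 25 in a Horner–Wadsworth–Emmons olefination, which is inherently E-selective at the new bond and runs cold enough to hold the C9'=C10' geometry.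

Further compounds
F1 | step 4 | rac-4-hydroxy-2,2-dimethylcyclohexan-1-one | CC1(C)CC(O)CCC1=O
F2 | step 4 | 2,2-dimethylcyclohexane-1,4-dione | CC1(C)CC(=O)CCC1=O
F3 | step 12 | tert-butyl (1S)-2-hydroxy-4-[(3E)-5-hydroxy-3-methylpent-3-en-1-yn-1-yl]-3,5,5-trimethylcyclohex-3-en-1-yl carbonate (both C2 epimers) | OC/C=C(\C)C#CC1=C(C)C(O)[C@@H](OC(=O)OC(C)(C)C)CC1(C)C
F4 | step 15 | diethyl {(2E)-3-methyl-5-[(3aS,7aR)-5,5,7-trimethyl-2-oxo-3a,4,5,7a-tetrahydro-1,3-benzodioxol-6-yl]pent-2-en-4-yn-1-yl}phosphonate | CCOP(=O)(OCC)C/C=C(\C)C#CC1=C(C)[C@@H](O2)[C@@H](OC2=O)CC1(C)C
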